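**Retrosynthetic overview**

1. Locants used throughout: C1 = furanone carbon bonded to the ring oxygen and to C10; C2 = furanone CH; C3 = ketone; C4 = quaternary C(CH3)–O; C5 = ylidene CH; C6 = sp2 carbon bearing the lactone oxygen; C7, C11, C12 = butenolide β-carbon, α-carbon, C=O; C8 = acyloxy carbon; C9 = CH2; C10 = CH(CH3); C13 = CH2OAc.
2. Endgame: the C13 acetate and the C8 3-methylbut-2-enoate are put on last, on the bis-silyl ether of the tricyclic core.
3. Key disconnection, O–C1. Enabling feature: the furanone oxygen sits on C4, which is allylic to the C5=C6 enol-lactone bond of the 5-ylidene butenolide, and C1=C2–C3=O is a vinylogous ester. O–C4–C5=C6 therefore maps onto a 4,5-epoxide next to a C6–H butenolide, and C1–C3 onto a ring ynone. One base-triggered cascade (vinylogous E1cB epoxide opening, then 5-endo-dig oxa-Michael addition) should form the furanone ring, the oxygen bridge of the 11-oxabicyclo[6.2.1] core and the C5=C6 bond.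
4. The ten-membered epoxy ynone comes from a Nozaki–Hiyama–Kishi closure of C2–C3 (iodoalkyne onto epoxy aldehyde). The oxirane comes from a Sharpless epoxidation (sets C4), C5–C6 from a vinyllithium addition to a γ-hydroxybutenolide, and the butenolide from singlet-oxygen oxidation of a 2-silylfuran.
5. The furan is elaborated from furan-3-ylmethanol by silyl migration and lithiation/acylation at the furan 4-position; C10 is set by Rh-catalysed conjugate alkynylation and C8 by transfer hydrogenation. Ring order: furan (purchased) → butenolide (steps 8 and 11) → oxirane (step 12) → ten-membered carbocycle (step 15) → furanone and oxa-bridge together (step 17).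

Key step: step 17

Abbreviations: TBS = tert-butyldimethylsilyl, TIPS = tri(propan-2-yl)silyl, TES = triethylsilyl.

Remark: the sense of induction of (R)-DTBM-SEGPHOS in step 5 is assigned by analogy with simple β-methyl enones; should the alkynyl group add to the other face, the (S)-ligand is used without further change.

Remark: C6 is formed without control in step 11 and is carried as an epimer pair up to step 17, where both epimers pass through the same furanolate; the carbinol centre made at C3 in step 15 is likewise uncontrolled and is removed in step 16.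

**Route**

Step 1
Reactants: 1 furan-3-ylmethanol
Product: 2 tert-butyl(furan-3-ylmethoxy)dimethylsilane
Conditions: TBSCl, imidazole, DMF, rt
Reagents that add atoms: tert-butyldimethylsilyl chloride, CC(C)(C)[Si](C)(C)Cl
Why: Standard silylation of a primary alcohol; the silyl group is placed on oxygen so that it can be moved to carbon in step 2.

Step 2
Reactants: 2 tert-butyl(furan-3-ylmethoxy)dimethylsilane
Product: 4 [2-(tert-butyldimethylsilyl)furan-3-yl]methanol, via 2-lithiofuran 3 (not isolated)
Conditions: n-BuLi (1.2 equiv), HMPA, THF, −20 °C → rt; then H2O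
Reagents that add atoms: none
Why: Alkoxymethyl-directed lithiation at the furan 2-position followed by 1,4 O→C silyl migration (retro-Brook rearrangement), driven by formation of the lithium alkoxide, should place the silyl group on the carbon that is to become the lactone carbonyl C12.

Step 3
Reactants: 5 (E)-but-2-enoyl chloride; 6 N,O-dimethylhydroxylamine hydrochloride
Product: 7 (E)-N-methoxy-N-methylbut-2-enamide
Conditions: pyridine (2.2 equiv), CH2Cl2, 0 °C → rt
Reagents that add atoms: none
Why: Acylation of the hydroxylamine by the acid chloride (Weinreb amide formation) with retention of the E double bond.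

Step 4
Reactants: 4 [2-(tert-butyldimethylsilyl)furan-3-yl]methanol; 7 (E)-N-methoxy-N-methylbut-2-enamide
Product: 9 (E)-1-[5-(tert-butyldimethylsilyl)-4-(hydroxymethyl)furan-3-yl]but-2-en-1-one, via dilithio furan 8 (not isolated)
Conditions: n-BuLi (2.2 equiv), DME, 0 °C; then 7, −78 → 0 °C; then H2O
Reagents that add atoms: none
Why: With the 2-position blocked by silicon, the lithium alkoxide directs the second lithiation to the adjacent furan 4-position (directed ortho-metalation), and the Weinreb ketone synthesis should then give the enone by 1,2-addition without over-addition.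

Step 5
Reactants: 9 (E)-1-[5-(tert-butyldimethylsilyl)-4-(hydroxymethyl)furan-3-yl]but-2-en-1-one; 10 ethynyltri(propan-2-yl)silane
Product: 11 (3S)-1-[5-(tert-butyldimethylsilyl)-4-(hydroxymethyl)furan-3-yl]-3-methyl-5-[tri(propan-2-yl)silyl]pent-4-yn-1-one
Conditions: [Rh(OAc)(C2H4)2]2 (2.5 mol%), (R)-DTBM-SEGPHOS (6 mol%), 10 (2 equiv), 1,4-dioxane, 80 °C
Reagents that add atoms: none
Why: Rhodium-catalysed asymmetric conjugate alkynylation of a β-methyl enone; the chiral bisphosphine selects the enone face and so sets C10 (S), and the bulky silyl group on the alkyne suppresses alkyne dimerisation.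

Step 6
Reactants: 11 (3S)-β-alkynyl ketone
Product: 12 (1S,3S)-1-[5-(tert-butyldimethylsilyl)-4-(hydroxymethyl)furan-3-yl]-3-methyl-5-[tri(propan-2-yl)silyl]pent-4-yn-1-ol
Conditions: RuCl(p-cymene)[(S,S)-TsDPEN] (1 mol%), HCO2H/Et3N (5:2), DMF, rt
Reagents that add atoms: none
Why: Noyori asymmetric transfer hydrogenation of a heteroaryl alkyl ketone; the (S,S)-catalyst should deliver hydride to the face that gives the (S)-carbinol at C8 by catalyst control, and the alkyne and the free primary alcohol are tolerated.

Step 7
Reactants: 12 (1S,3S)-diol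
Product: 13 bis-TBS ether of 12 (primary and secondary hydroxyl both silylated)
Conditions: TBSOTf (2.5 equiv), 2,6-lutidine, CH2Cl2, −78 → 0 °C
Reagents that add atoms: tert-butyldimethylsilyl trifluoromethanesulfonate, CC(C)(C)[Si](C)(C)OS(=O)(=O)C(F)(F)F
Why: Silylation under amine-buffered conditions generates no free alkoxide, so the furyl silane is not lost by C→O silyl migration (Brook rearrangement).

Step 8
Reactants: 13 bis-TBS ether
Product: 16 5-hydroxy-3-[(TBS-oxy)methyl]-4-[(1S,3S)-1-(TBS-oxy)-3-methyl-5-(TIPS)pent-4-yn-1-yl]furan-2(5H)-one (anomer pair), via endoperoxide 14 (not isolated), via silyl ester 15 (not isolated)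
Conditions: O2, visible light, tetraphenylporphyrin (cat.), CH2Cl2, −78 °C; then H2O, silica gel
Reagents that add atoms: oxygen, O=O
Why: Singlet-oxygen [4+2] cycloaddition to the 2-silylfuran followed by 1,2-silyl migration opens the endoperoxide regiospecifically, so that the silicon-bearing carbon should become the lactone carbonyl C12 and C6 the hemiacetal carbon.

Step 9
Reactants: 17 prop-2-yn-1-ol
Product: 19 (E)-3-iodo-2-methylprop-2-en-1-ol, via alkenylalane 18 (not isolated)
Conditions: AlMe3 (3 equiv), Cp2ZrCl2 (0.25 equiv), CH2Cl2, 0 °C → rt; then I2, THF, −30 → 0 °C; aqueous work-up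
Reagents that add atoms: trimethylaluminium, C[Al](C)C; iodine, II
Why: Negishi carboalumination adds methyl and aluminium syn across the alkyne with aluminium at the terminal carbon, and iodinolysis with retention should give the E vinyl iodide.

Step 10
Reactants: 19 (E)-3-iodo-2-methylprop-2-en-1-ol
Product: 20 triethyl{[(E)-3-iodo-2-methylprop-2-en-1-yl]oxy}silane
Conditions: TESCl, imidazole, CH2Cl2, 0 °C
Reagents that add atoms: chlorotriethylsilane, CC[Si](Cl)(CC)CC
Why: Routine silylation that masks the hydroxyl during the iodine–lithium exchange and is removed again in the acidic work-up of step 11.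

Step 11
Reactants: 16 γ-hydroxybutenolide; 20 TES-protected vinyl iodide
Product: 23 5-[(E)-3-hydroxy-2-methylprop-1-en-1-yl]-3-[(TBS-oxy)methyl]-4-[(1S,3S)-1-(TBS-oxy)-3-methyl-5-(TIPS)pent-4-yn-1-yl]furan-2(5H)-one (epimer pair at C6), via vinyllithium 21 (not isolated), via dilithium adduct 22 (not isolated)
Conditions: 20 (2.5 equiv), t-BuLi (5.0 equiv), Et2O, −78 °C; then 16, THF, −78 → −20 °C; then 1 M HCl, THF, 0 °C
Reagents that add atoms: none
Why: Iodine–lithium exchange proceeds with retention of the E geometry; one equivalent of the vinyllithium opens the lactol to the aldehyde carboxylate and a second adds 1,2 to the aldehyde (organometallic addition to a γ-hydroxybutenolide), and acidification should lactonise the (E)-hydroxy acid and remove the TES group, with no control needed at C6.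

Step 12
Reactants: 23 allylic alcohol
Product: 24 epoxy alcohol: 23 with the side-chain alkene converted into a (2R,3R)-3-(hydroxymethyl)-3-methyloxiran-2-yl group (C4–C5 epoxide; epimer pair at C6)
Conditions: Ti(OiPr)4 (10 mol%), D-(−)-diethyl tartrate (12 mol%), t-BuOOH (2 equiv), 4 Å MS, CH2Cl2, −20 °C
Reagents that add atoms: tert-butyl hydroperoxide, CC(C)(C)OO
Why: Sharpless asymmetric epoxidation of an (E)-trisubstituted primary allylic alcohol; the D-tartrate directs oxygen to the face that sets the C4–O configuration of the target by reagent control over the neighbouring C6 centre, and the electron-poor butenolide alkene is left alone.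

Step 13
Reactants: 24 epoxy alcohol
Product: 25 iodoalkyne: 24 with iodine in place of the TIPS group
Conditions: AgF (1.5 equiv), N-iodosuccinimide (1.3 equiv), MeCN, rt, dark
Reagents that add atoms: N-iodosuccinimide, O=C1CCC(=O)N1I
Why: Silver-assisted desilylative iodination; silver activation of the alkyne makes the C(sp)–Si bond far more labile towards fluoride than the O–Si bonds, and the silver acetylide is iodinated in place.

Step 14
Reactants: 25 iodoalkyne epoxy alcohol
Product: 26 (2S,3R)-2-methyloxirane-2-carbaldehyde carrying the iodoalkynyl butenolide on C3 (C3 aldehyde; epimer pair at C6)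
Conditions: Dess–Martin periodinane, CH2Cl2, 0 °C → rt
Reagents that add atoms: none
Why: Dess–Martin oxidation is neutral and amine-free, so the base-labile pairing of acidic C6–H and neighbouring epoxide is not triggered early; the aldehyde carbon is quaternary-substituted and cannot epimerise.

Step 15
Reactants: 26 epoxy aldehyde
Product: 28 ten-membered propargylic alcohol (C3 carbinol; C1≡C2; 4,5-epoxide; butenolide fused at C6–C7; 8S OTBS; 10S methyl; epimers at C3 and C6), via alkynylchromium 27 (not isolated)
Conditions: CrCl2 (8 equiv), NiCl2 (2 mol%), THF, rt, syringe-pump addition to a final 0.002 M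
Reagents that add atoms: none
Why: Intramolecular Nozaki–Hiyama–Kishi reaction; the trivalent alkynylchromium adds chemoselectively to the aldehyde under non-basic conditions that spare the epoxide, the lactone and the acidic C6–H, high dilution favours ring closure, and the new carbinol centre is inconsequential.

Step 16
Reactants: 28 ten-membered propargylic alcohol
Product: 29 ten-membered epoxy ynone (C3 ketone conjugated to C1≡C2; (4S,5R)-epoxide; epimer pair at C6)
Conditions: Dess–Martin periodinane, CH2Cl2, 0 °C
Reagents that add atoms: none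
Why: Dess–Martin oxidation of a propargylic alcohol to the ynone under neutral conditions, which removes the uncontrolled C3 centre and installs the Michael acceptor for step 17.

Step 17
Reactants: 29 ten-membered epoxy ynone
Product: 31 bis-TBS ether of the tricyclic core (target skeleton with OTBS at C8 and C13), via hydroxy ynone 30 (not isolated)
Conditions: Cs2CO3 (0.3 equiv), MeCN, 0 °C → rt
Reagents that add atoms: none
Why: Carbonate removes the butenolide C6–H (the most acidic proton, giving an aromatic 2-oxidofuran), and the furanolate expels the adjacent C5–O bond of the oxirane in a vinylogous E1cB step that releases the three-ring strain, creates the C5=C6 enol-lactone bond and frees the C4 alkoxide of 30, which adds to C1 of the bent ring ynone in a 5-endo-dig oxa-Michael addition; protonation of the allenolate gives the furan-3(2H)-one. The closest known reaction types are the base-induced eliminative opening of epoxides β to an enolisable carbonyl and the base- or gold-mediated cycloisomerisation of α′-hydroxy ynones to 3(2H)-furanones. The furanone ring closes 5-endo-dig through the O–C1 bond, and because O, C1 and C4 all lie on the carbocycle the same bond closes the nine-membered oxacycle transannularly, so the 11-oxabicyclo[6.2.1] core arises in one operation. No new stereocentre is formed: C4 keeps the configuration from step 12 because its C–O bond is never broken, both C6 epimers converge on one furanolate, and the C5=C6 geometry (C4 cis to C7) is dictated by the ten-membered ring in which the elimination takes place. The step needs C6–H to be removed in preference to the propargylic C10–H and C5–O rather than C13–O to leave; the aromatic stabilisation of the furanolate, the epoxide strain and the poor leaving-group ability of the C13 silyl ether secure this, and attack at C2 (4-exo) is geometrically excluded.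

Step 18
Reactants: 31 bis-TBS tricyclic core
Product: 32 diol of the tricyclic core (free OH at C8 and C13)
Conditions: HF·pyridine, pyridine, THF, 0 °C → rt
Reagents that add atoms: none
Why: Buffered fluoride desilylation removes both silyl ethers without touching the vinylogous ester or the ylidene butenolide.

Step 19
Reactants: 32 diol
Product: 33 C13 monoacetate (free OH at C8)
Conditions: AcCl (1.1 equiv), 2,4,6-collidine, CH2Cl2, −78 °C
Reagents that add atoms: acetyl chloride, CC(Cl)=O
Why: Kinetically selective acetylation of the unhindered primary allylic alcohol over the hindered secondary C8 hydroxyl with a non-nucleophilic base.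

Step 20
Reactants: 33 C13 monoacetate
Product: 34 target CNP0102620.1
Conditions: 3-methylbut-2-enoyl chloride (1.5 equiv), pyridine, DMAP (cat.), CH2Cl2, 0 °C
Reagents that add atoms: 3-methylbut-2-enoyl chloride, CC(C)=CC(Cl)=O
Why: Acylation of the remaining secondary alcohol with retention at C8; the weak base pyridine limits deconjugation of the senecioyl unit through a vinylketene.

**Compound list**

1 | furan-3-ylmethanol | OCc1ccoc1 | starting material
2 | tert-butyl(furan-3-ylmethoxy)dimethylsilane | CC(C)(C)[Si](C)(C)OCc1ccoc1 | intermediate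
3 | tert-butyl[(2-lithiofuran-3-yl)methoxy]dimethylsilane | [Li]c1occc1CO[Si](C)(C)C(C)(C)C | intermediate
4 | [2-(tert-butyldimethylsilyl)furan-3-yl]methanol | CC(C)(C)[Si](C)(C)c1occc1CO | intermediate
5 | (E)-but-2-enoyl chloride | C/C=C/C(Cl)=O | starting material
6 | N,O-dimethylhydroxylamine hydrochloride | CNOC.Cl | starting material
7 | (E)-N-methoxy-N-methylbut-2-enamide | C/C=C/C(=O)N(C)OC | intermediate
8 | lithium [2-(tert-butyldimethylsilyl)-4-lithiofuran-3-yl]methanolate | [Li]OCc1c([Li])coc1[Si](C)(C)C(C)(C)C | intermediate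
9 | (E)-1-[5-(tert-butyldimethylsilyl)-4-(hydroxymethyl)furan-3-yl]but-2-en-1-one | C/C=C/C(=O)c1coc([Si](C)(C)C(C)(C)C)c1CO | intermediate
10 | ethynyltri(propan-2-yl)silane | C#C[Si](C(C)C)(C(C)C)C(C)C | starting material
11 | (3S)-1-[5-(tert-butyldimethylsilyl)-4-(hydroxymethyl)furan-3-yl]-3-methyl-5-[tri(propan-2-yl)silyl]pent-4-yn-1-one | CC(C)[Si](C(C)C)(C(C)C)C#C[C@@H](C)CC(=O)c1coc([Si](C)(C)C(C)(C)C)c1CO | intermediate
12 | (1S,3S)-1-[5-(tert-butyldimethylsilyl)-4-(hydroxymethyl)furan-3-yl]-3-methyl-5-[tri(propan-2-yl)silyl]pent-4-yn-1-ol | CC(C)[Si](C(C)C)(C(C)C)C#C[C@@H](C)C[C@H](O)c1coc([Si](C)(C)C(C)(C)C)c1CO | intermediate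
13 | bis-TBS ether of 12 | CC(C)[Si](C(C)C)(C(C)C)C#C[C@@H](C)C[C@H](O[Si](C)(C)C(C)(C)C)c1coc([Si](C)(C)C(C)(C)C)c1CO[Si](C)(C)C(C)(C)C | intermediate
14 | 2,5-endoperoxide of 13 (2,3,7-trioxabicyclo[2.2.1]hept-5-ene) | CC(C)[Si](C(C)C)(C(C)C)C#C[C@@H](C)C[C@H](O[Si](C)(C)C(C)(C)C)C1=C(CO[Si](C)(C)C(C)(C)C)C2([Si](C)(C)C(C)(C)C)OOC1O2 | intermediate
15 | TBS ester of the ring-opened (Z)-4-oxobut-2-enoic acid | CC(C)[Si](C(C)C)(C(C)C)C#C[C@@H](C)C[C@H](O[Si](C)(C)C(C)(C)C)/C(C=O)=C(\CO[Si](C)(C)C(C)(C)C)C(=O)O[Si](C)(C)C(C)(C)C | intermediate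
16 | 5-hydroxy-3-[(TBS-oxy)methyl]-4-[(1S,3S)-1-(TBS-oxy)-3-methyl-5-(TIPS)pent-4-yn-1-yl]furan-2(5H)-one (anomer pair) | CC(C)[Si](C(C)C)(C(C)C)C#C[C@@H](C)C[C@H](O[Si](C)(C)C(C)(C)C)C1=C(CO[Si](C)(C)C(C)(C)C)C(=O)OC1O | intermediate
17 | prop-2-yn-1-ol | C#CCO | starting material
18 | alkenylalane: dimethylaluminium alkoxide of (E)-3-(dimethylalumanyl)-2-methylprop-2-en-1-ol | C[Al](C)OC/C(C)=C/[Al](C)C | intermediate
19 | (E)-3-iodo-2-methylprop-2-en-1-ol | OC/C(C)=C/I | intermediate
20 | triethyl{[(E)-3-iodo-2-methylprop-2-en-1-yl]oxy}silane | CC[Si](CC)(CC)OC/C(C)=C/I | intermediate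
21 | triethyl{[(E)-3-lithio-2-methylprop-2-en-1-yl]oxy}silane | CC[Si](CC)(CC)OC/C(C)=C/[Li] | intermediate
22 | dilithium salt of the (E)-4-hydroxy-2-enoic acid adduct (C6 alkoxide, C12 carboxylate, TES ether intact; C6 epimers) | CC(C)[Si](C(C)C)(C(C)C)C#C[C@@H](C)C[C@H](O[Si](C)(C)C(C)(C)C)/C(C(O[Li])/C=C(\C)CO[Si](CC)(CC)CC)=C(\CO[Si](C)(C)C(C)(C)C)C(=O)O[Li] | intermediate
23 | 5-[(E)-3-hydroxy-2-methylprop-1-en-1-yl]-3-[(TBS-oxy)methyl]-4-[(1S,3S)-1-(TBS-oxy)-3-methyl-5-(TIPS)pent-4-yn-1-yl]furan-2(5H)-one (C6 epimers) | CC(C)[Si](C(C)C)(C(C)C)C#C[C@@H](C)C[C@H](O[Si](C)(C)C(C)(C)C)C1=C(CO[Si](C)(C)C(C)(C)C)C(=O)OC1/C=C(\C)CO | intermediate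
24 | epoxy alcohol: 23 with a (2R,3R)-3-(hydroxymethyl)-3-methyloxiran-2-yl group on the lactone (C6 epimers) | CC(C)[Si](C(C)C)(C(C)C)C#C[C@@H](C)C[C@H](O[Si](C)(C)C(C)(C)C)C1=C(CO[Si](C)(C)C(C)(C)C)C(=O)OC1[C@H]2O[C@]2(C)CO | intermediate
25 | iodoalkyne epoxy alcohol (24 with I in place of TIPS) | IC#C[C@@H](C)C[C@H](O[Si](C)(C)C(C)(C)C)C1=C(CO[Si](C)(C)C(C)(C)C)C(=O)OC1[C@H]2O[C@]2(C)CO | intermediate
26 | (2S,3R)-2-methyloxirane-2-carbaldehyde bearing the iodoalkynyl butenolide on C3 (C6 epimers) | IC#C[C@@H](C)C[C@H](O[Si](C)(C)C(C)(C)C)C1=C(CO[Si](C)(C)C(C)(C)C)C(=O)OC1[C@H]2O[C@]2(C)C=O | intermediate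
27 | alkynylchromium dichloride derived from 26 | Cl[Cr](Cl)C#C[C@@H](C)C[C@H](O[Si](C)(C)C(C)(C)C)C1=C(CO[Si](C)(C)C(C)(C)C)C(=O)OC1[C@H]2O[C@]2(C)C=O | intermediate
28 | ten-membered propargylic alcohol (C3–OH, C1≡C2, 4,5-epoxide, 12,6-lactone, 8S OTBS, 10S methyl; epimers at C3 and C6) | OC1C#C[C@@H](C)C[C@H](O[Si](C)(C)C(C)(C)C)C2=C(CO[Si](C)(C)C(C)(C)C)C(=O)OC2[C@H]3O[C@]13C | intermediate
29 | ten-membered epoxy ynone (C3 ketone, (4S,5R)-epoxide; C6 epimers) | O=C1C#C[C@@H](C)C[C@H](O[Si](C)(C)C(C)(C)C)C2=C(CO[Si](C)(C)C(C)(C)C)C(=O)OC2[C@H]3O[C@]13C | intermediate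
30 | (4S)-4-hydroxy ring ynone with the C5=C6 ylidene butenolide | O=C1C#C[C@@H](C)C[C@H](O[Si](C)(C)C(C)(C)C)C2=C(CO[Si](C)(C)C(C)(C)C)C(=O)O/C2=C/[C@]1(C)O | intermediate
31 | bis-TBS ether of the tricyclic core (OTBS at C8 and C13) | CC(C)(C)[Si](C)(C)OCC1=C2/C(=C\[C@]3(C)OC(=CC3=O)[C@@H](C)C[C@@H]2O[Si](C)(C)C(C)(C)C)OC1=O | intermediate
32 | diol of the tricyclic core (OH at C8 and C13) | OCC1=C2/C(=C\[C@]3(C)OC(=CC3=O)[C@@H](C)C[C@@H]2O)OC1=O | intermediate
33 | C13 monoacetate (OH at C8) | CC(=O)OCC1=C2/C(=C\[C@]3(C)OC(=CC3=O)[C@@H](C)C[C@@H]2O)OC1=O | intermediate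
34 | CNP0102620.1 | CC(=O)OCC1=C2/C(=C\[C@]3(C)OC(=CC3=O)[C@@H](C)C[C@@H]2OC(=O)C=C(C)C)OC1=O | target

**Count and risks**

Total step count: 20. Longest linear sequence: 17 (steps 1, 2, 4–8, 11–20).

Three steps most likely to fail:

1. Step 15 (ring closure). Oligomerisation may outrun closure of the strained cyclodecyne ring, or CrCl2 may reduce the epoxy aldehyde before the alkynylchromium adds. The fallback closes the ring through a cis-alkene instead of the alkyne and sets out from 25. Diimide (from potassium azodicarboxylate and AcOH) should reduce the iodoalkyne to the (Z)-iodoalkene epoxy alcohol F1. Dess–Martin oxidation gives the (Z)-iodoalkene epoxy aldehyde F2. A Nozaki–Hiyama–Kishi cyclisation (CrCl2, NiCl2 cat., DMSO, high dilution) gives the ten-membered (Z)-allylic alcohol F3, a far less strained ring. Dess–Martin oxidation gives the ring (Z)-enone F4. Cs2CO3 in MeCN opens the epoxide as in step 17 to the α′-hydroxy dienone F5. A Wacker-type oxidative cyclisation with divalent palladium (PdCl2(MeCN)2, p-benzoquinone, THF) then forms the O–C1 bond and comes back to the route at 31.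

2. Step 17 (cascade). Base-induced isomerisation of the ynone to an allenone through the propargylic C10–H, or conjugate addition to the ynone, may compete before the alkoxide is released, and loss of the C13 silyloxide from the furanolate is a further leak. The fallback separates the two events and sets out from 28. Cs2CO3 in MeCN, acting on the propargylic alcohol where no Michael acceptor is present, should give the ylidene diol F6. MnO2 in CH2Cl2 oxidises only the propargylic alcohol and gives the hydroxy ynone 30, now isolated. Monovalent gold (Ph3PAuNTf2, 2 mol%, CH2Cl2, rt) catalyses the 5-endo-dig cycloisomerisation and comes back to the route at 31.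

3. Step 11 (C5–C6 bond). Attack of the vinyllithium on the lactone carbonyl of the closed lactol, or base-induced migration of the doubly allylic C6–H double-bond system during the addition, may erode the product. The fallback builds the same bond by a vinylogous aldol route and sets out from 16. NaBH4 in MeOH reduces the lactol through its open aldehyde form and gives the C6-unsubstituted butenolide F7. TBSOTf and Et3N give the 2-silyloxyfuran F8. A vinylogous Mukaiyama aldol addition to methacrolein (BF3·OEt2, CH2Cl2, −78 °C) gives the secondary allylic alcohol F9. A Re2O7-catalysed 1,3-transposition of the allylic alcohol moves the hydroxyl to the primary position with formation of the E trisubstituted alkene and comes back to the route at 23.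

**Further compounds**

F1 | step 15 | (Z)-iodoalkene epoxy alcohol | I/C=C\[C@@H](C)C[C@H](O[Si](C)(C)C(C)(C)C)C1=C(CO[Si](C)(C)C(C)(C)C)C(=O)OC1[C@H]2O[C@]2(C)CO
F2 | step 15 | (Z)-iodoalkene epoxy aldehyde | I/C=C\[C@@H](C)C[C@H](O[Si](C)(C)C(C)(C)C)C1=C(CO[Si](C)(C)C(C)(C)C)C(=O)OC1[C@H]2O[C@]2(C)C=O
F3 | step 15 | ten-membered (Z)-allylic alcohol | OC1/C=C\[C@@H](C)C[C@H](O[Si](C)(C)C(C)(C)C)C2=C(CO[Si](C)(C)C(C)(C)C)C(=O)OC2[C@H]3O[C@]13C
F4 | step 15 | ring (Z)-enone | O=C1/C=C\[C@@H](C)C[C@H](O[Si](C)(C)C(C)(C)C)C2=C(CO[Si](C)(C)C(C)(C)C)C(=O)OC2[C@H]3O[C@]13C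
F5 | step 15 | α′-hydroxy dienone | O=C1/C=C\[C@@H](C)C[C@H](O[Si](C)(C)C(C)(C)C)C2=C(CO[Si](C)(C)C(C)(C)C)C(=O)O/C2=C/[C@]1(C)O
F6 | step 17 | ylidene diol | OC1C#C[C@@H](C)C[C@H](O[Si](C)(C)C(C)(C)C)C2=C(CO[Si](C)(C)C(C)(C)C)C(=O)O/C2=C/[C@]1(C)O
F7 | step 11 | C6-unsubstituted butenolide | CC(C)[Si](C(C)C)(C(C)C)C#C[C@@H](C)C[C@H](O[Si](C)(C)C(C)(C)C)C1=C(CO[Si](C)(C)C(C)(C)C)C(=O)OC1
F8 | step 11 | 2-silyloxyfuran | CC(C)[Si](C(C)C)(C(C)C)C#C[C@@H](C)C[C@H](O[Si](C)(C)C(C)(C)C)c1coc(O[Si](C)(C)C(C)(C)C)c1CO[Si](C)(C)C(C)(C)C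
F9 | step 11 | secondary allylic alcohol | CC(C)[Si](C(C)C)(C(C)C)C#C[C@@H](C)C[C@H](O[Si](C)(C)C(C)(C)C)C1=C(CO[Si](C)(C)C(C)(C)C)C(=O)OC1C(O)C(C)=C
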